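## The problem

1. Target 14 is (3R,4R)-4-[(3,4-dihydroxyphenyl)methyl]-3-[(3,4-dimethoxyphenyl)methyl]oxolan-2-one. It is a γ-lactone (ring C: O1, C2 carbonyl, C3, C4, C5) with the dimethoxybenzyl arm (ring A) at C3 and the catechol arm (ring B) at C4, the two arms trans.
2. These labels are used for the same atoms in all intermediates.
3. No ring is hard to close; the hard bond is C3–C4, which joins two adjacent methine stereocentres and also the two C6–C3 halves of the molecule.
4. The oxygenated carbons C2 and C5 stand in a 1,4-relation, so C3 and C4 are both donor carbons by nature (each α to a carbonyl-level carbon), and no simple polar reaction joins them.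
5. The carbon skeleton is C2-symmetric, and only the oxidation level (C2 acid, C5 alcohol) and the O-substituents (ring A methylated, ring B free) break the symmetry. A synthesis must tie these two differences together, ring A next to the carbonyl group, although the rings lie too far from ring C to be told apart afterwards.
6. C3 carries an acidic hydrogen and can be equilibrated, the trans lactone being the more stable, whereas C4 is fixed once C5 is at the alcohol level. C4 can therefore control C3, and only C4 needs absolute control.
7. The feature that opens the key step is the chain C2–C3–C4–C5. With C5 raised to the acid level it is a 2,3-dibenzylsuccinic acid, in which C3 and C4 are the enolisable α-carbons of two 3-arylpropanoic acids, one bearing ring A and one bearing ring B.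
8. The catechol of ring B does not survive base with air, one-electron oxidants or alkylating agents and must stay masked to the end. Both rings are electron-rich and are attacked by carbocations and halogenating agents, and the lactone does not tolerate hydride or hard nucleophiles.

## Retrosynthesis

**14 ⇒ 13 (the two O–C bonds of a ketal).**
- The last step should only uncover ring B, so the two phenolic hydrogens of 14 become one isopropylidene bridge in 13.
- Benzyl ethers would cost an extra step, because the acid group of 1 is benzylated as well and must be freed again.
- A methylene bridge would need a Lewis acid for removal, which also threatens the methyl ethers of ring A.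
- The ketal goes on in one step and is inert to amide bases, divalent copper and borohydride.
- The forward reaction needs only aqueous acid under argon, to which the lactone, ring A and C3 are indifferent.

**13 ⇒ 12 ⇒ 11 (O1–C2, and the configuration at C3).**
- Opening ring C at the acyl–oxygen bond gives the γ-hydroxy tert-butyl ester 11.
- The neighbouring cut O1–C5 would need a leaving group at C5 and a free acid, that is, two more functional-group changes.
- The real gain is stereochemical. C3–H of the lactone is acidic and 13 is the more stable isomer, so 11 may be a mixture at C3.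
- Closure gives the mixture 12, and the same base drains it to 13. The precursor then has one stereocentre that matters, C4.
- The forward reaction must close onto a hindered ester (5-exo-trig). It must equilibrate under catalytic, protic base, so that thermodynamics and not kinetic protonation sets C3.

**11 ⇒ 10 (oxidation level of C5).**
- C5 is raised from carbinol to acyl level, as an N-acyloxazolidinone. C2 and C5 are then both carboxyl derivatives, and 10 is a succinate.
- The two ends stay distinguishable, because LiBH4 reduces the imide and leaves the tert-butyl ester.
- Which carbonyl becomes the lactone carbonyl is decided by which partner carries which acyl derivative. No reagent has to tell ring A from ring B.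

**10 ⇒ 5 + 7, through 8 and 9 (C3–C4, the key cut).**
- This is the only cut that divides the molecule into two halves of the same size and kind.
- The exocyclic cuts at C3–CH2 or C4–CH2 leave a chiral lactone that is hardly simpler than the target.
- Both fragments are 3-arylpropanoic acid derivatives with no stereocentre in the chain.
- Both carbons are donors, so the union must be oxidative: enolates 8 and 9 are joined while divalent copper takes up two electrons.
- The auxiliary sits on the ring B half because its α-carbon becomes C4, the centre that cannot be corrected later. The ring A half needs no auxiliary.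
- The forward reaction must give cross- over homocoupling and facial control at C4.

**5 ⇒ 2 + 3, 2 ⇒ 1, 7 ⇒ 6 (acyl–heteroatom bonds).**
- Acids 1 and 6 are bought with rings B and A and with all the carbons of their halves.
- Auxiliary 3 is commercial and is recovered in step 5.
- Only a ketalisation, an N-acylation and an esterification are needed.

## Roads not taken

**Alternative 1:**
- Cut: the exocyclic bond between C3 and the methylene of the ring A arm.
- Forward key step: the lithium enolate of the enantiopure lactone A1 is alkylated with bromide A2, which enters anti to the C4 arm and gives 13.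
- This is the route most chemists would draw first, and its last bond formation is reliable.
- Its weakness lies earlier. A1 already holds the one stereocentre that needs absolute control, so the whole stereochemical problem moves into a precursor.
- That precursor takes about as many steps as the entire chosen route. The options are auxiliary alkylation with a two-carbon unit, reduction and closure, or Stobbe condensation, asymmetric hydrogenation and chemoselective reduction.
- The two halves enter in unlike form, the sequence is linear, and A2 is a labile, self-alkylating benzylic halide.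
- The chosen plan makes the central bond and C4 in one operation from two acids that already hold all their carbons.

**Alternative 2:**
- Cut: the two C–H bonds at C3 and C4, which leads back to the flat, achiral butenolide A3.
- Forward key step: enantioselective reduction of the C3=C4 double bond by asymmetric hydrogenation, copper hydride conjugate reduction or an ene-reductase, followed by equilibration at C3.
- The double bond is tetrasubstituted, the least reactive class of enoate for all three methods.
- It is flanked by two nearly identical benzyl arms, so a catalyst finds little to distinguish the faces.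
- A3 must also be assembled by two separate carbon–carbon couplings on a preformed five-membered core, so the run-up is longer than that to 5 and 7.
- The chosen plan draws its facial control from a covalently bound group two atoms from the reacting carbon.

**Alternative 3:**
- Cut: C3–C4 again, but in the symmetric sense.
- Forward key step: oxidative homocoupling of enolate 8 alone gives the C2-symmetric bis-imide A4, with both centres under auxiliary control and no cross-selectivity problem.
- Reduction of both imides and oxidative lactonisation of either homotopic carbinol would lead to lactone A5.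
- The two rings of A5 are identical and differ only in their distance from C2.
- No reagent would unmask and methylate only the ring on the C3 arm, so the symmetric plan solves the easier half of the problem and leaves the harder half open.
- The chosen plan writes the difference into the two partners before they are joined.

Key step: step 4

Remark: compounds 1, 3 and 6 and the reagents over the arrows are taken to be commercial. The locants in systematic names are those of the named compound, while C2–C5 in running text always mean the atoms of ring C.

## Steps

Step 1
Reactants: 1 3-(3,4-dihydroxyphenyl)propanoic acid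
Product: 2 3-(2,2-dimethyl-1,3-benzodioxol-5-yl)propanoic acid
Conditions: Me2C(OMe)2, p-TsOH·H2O (cat.), toluene, reflux, MeOH trapped in a Soxhlet thimble of CaCl2
Reagents that add atoms: 2,2-dimethoxypropane, COC(C)(C)OC
Why: Acid-catalysed transketalisation of a catechol; continuous removal of methanol drives the otherwise unfavourable equilibrium and keeps the carboxylic acid from being esterified. No stereocentre is involved.

Step 2
Reactants: 2 3-(2,2-dimethyl-1,3-benzodioxol-5-yl)propanoic acid; 3 (4S)-4-benzyl-1,3-oxazolidin-2-one
Product: 5 (4S)-4-benzyl-3-[3-(2,2-dimethyl-1,3-benzodioxol-5-yl)propanoyl]-1,3-oxazolidin-2-one, via mixed pivalic anhydride 4 (not isolated)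
Conditions: PivCl, Et3N, THF, −20 °C; then LiCl, 3, −20 → 23 °C
Reagents that add atoms: pivaloyl chloride, CC(C)(C)C(=O)Cl (its acyl group stands in 4 only and leaves again as pivalate)
Why: N-acylation of an oxazolidinone through a mixed anhydride; the bulk of the pivaloyl group directs attack to the arylpropanoyl carbonyl, and LiCl makes the carbamate N–H acidic enough for Et3N. The stereocentre of 3 is not touched.

Step 3
Reactants: 6 3-(3,4-dimethoxyphenyl)propanoic acid
Product: 7 tert-butyl 3-(3,4-dimethoxyphenyl)propanoate
Conditions: Cl3CC(=NH)Ot-Bu, CH2Cl2–cyclohexane, 23 °C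
Reagents that add atoms: tert-butyl 2,2,2-trichloroacetimidate, CC(C)(C)OC(=N)C(Cl)(Cl)Cl
Why: Imidate esterification, in which the acid itself protonates the imidate and takes up the tert-butyl group; no added strong acid is present, so ring A is not alkylated.

Step 4
Reactants: 5 (4S)-4-benzyl-3-[3-(2,2-dimethyl-1,3-benzodioxol-5-yl)propanoyl]-1,3-oxazolidin-2-one; 7 tert-butyl 3-(3,4-dimethoxyphenyl)propanoate
Product: 10 tert-butyl (3R)-4-[(4S)-4-benzyl-2-oxo-1,3-oxazolidin-3-yl]-2-[(3,4-dimethoxyphenyl)methyl]-3-[(2,2-dimethyl-1,3-benzodioxol-5-yl)methyl]-4-oxobutanoate (both epimers at C-2 of the butanoate), via lithium Z-enolate 8 (not isolated), via lithium ester enolate 9 (not isolated)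
Conditions: 5 (1 equiv) + 7 (2 equiv) added to LiN(i-Pr)2 (3.1 equiv), THF, −78 °C; then Cu(2-ethylhexanoate)2 (3.1 equiv), THF, −78 → 0 °C; aq NH4Cl/NH3
Reagents that add atoms: LiN(i-Pr)2, [Li]N(C(C)C)C(C)C (lithium in 8 and 9 only; 10 holds nothing but atoms of 5 and 7)
Why: The step is an intermolecular oxidative enolate heterocoupling, the closest known reaction type being the union of N-acyloxazolidinone enolates with ester or ketone enolates by soluble carboxylates of divalent copper or by Fe(acac)3. LiN(i-Pr)2 turns 5 into the chelated Z-enolate 8 and 7 into 9; 8, a bidentate ligand, is expected to bind divalent copper and lose one electron within the complex, the electrophilic α-imide radical so formed is captured by the more electron-rich 9, and the resulting radical anion passes its electron to a second divalent copper. The bond made is C3–C4, a union of two donor carbons; no ring is closed here, and ring C follows in step 6 by a 5-exo-trig acyl substitution. C4 is controlled by the benzyl group of the auxiliary: it covers one face of the planar, chelated enolate or radical, 9 approaches from the other face in the sense known from alkylations of such enolates, and with the (4S) auxiliary and the priority order imide C=O > C3 > CH2 this gives (R). C3 is under no reliable control, and 10 is taken on as a pair of C3 epimers that step 6 makes converge. The selectivity needed is cross- over homocoupling; it rests on the unlike character of the partners (chelating, less electron-rich imide enolate against non-chelating, electron-rich ester enolate), on the excess of the cheap 7, and on the large polarity difference among the possible coupling products, which should make separation easy. The aryl ethers and the ketal of rings A and B are not oxidised by a copper carboxylate, and the bulky tert-butyl ester keeps 9 from Claisen condensation at −78 °C.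

Step 5
Reactants: 10 tert-butyl (3R)-4-[(4S)-4-benzyl-2-oxo-1,3-oxazolidin-3-yl]-2-[(3,4-dimethoxyphenyl)methyl]-3-[(2,2-dimethyl-1,3-benzodioxol-5-yl)methyl]-4-oxobutanoate
Product: 11 tert-butyl (3R)-2-[(3,4-dimethoxyphenyl)methyl]-4-(2,2-dimethyl-1,3-benzodioxol-5-yl)-3-(hydroxymethyl)butanoate (both epimers at C-2 of the butanoate)
Conditions: LiBH4, H2O (1 equiv), Et2O, 0 °C
Reagents that add atoms: none
Why: Reductive cleavage of an N-acyloxazolidinone with LiBH4; the imide carbonyl, activated by the carbamate, is reduced through the aldehyde to the carbinol, while the tert-butyl ester and the ketal are inert at 0 °C. C4 ceases to be α to a carbonyl group and is fixed from here on; 3 is recovered.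

Step 6
Reactants: 11 tert-butyl (3R)-2-[(3,4-dimethoxyphenyl)methyl]-4-(2,2-dimethyl-1,3-benzodioxol-5-yl)-3-(hydroxymethyl)butanoate
Product: 13 (3R,4R)-3-[(3,4-dimethoxyphenyl)methyl]-4-[(2,2-dimethyl-1,3-benzodioxol-5-yl)methyl]oxolan-2-one, via C3-epimeric lactone mixture 12 (not isolated)
Conditions: t-BuOK (0.2 equiv), t-BuOH–THF, 23 °C, argon; AcOH quench
Reagents that add atoms: none
Why: Base-catalysed lactonisation (5-exo-trig intramolecular transesterification), in which the expelled tert-butoxide carries the chain, followed in the same flask by thermodynamic epimerisation of 12 through the lactone enolate. In the protic medium with catalytic base C3 is set by the fixed centre C4, the trans arrangement of the two arms being the more stable. No tert-butyl cation is formed, so rings A and B are not alkylated.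

Step 7
Reactants: 13 (3R,4R)-3-[(3,4-dimethoxyphenyl)methyl]-4-[(2,2-dimethyl-1,3-benzodioxol-5-yl)methyl]oxolan-2-one
Product: 14 (3R,4R)-4-[(3,4-dihydroxyphenyl)methyl]-3-[(3,4-dimethoxyphenyl)methyl]oxolan-2-one
Conditions: TFA–H2O–CH2Cl2, 0 → 23 °C, argon, degassed solvents; evaporation
Reagents that add atoms: none
Why: Acid hydrolysis of a catechol isopropylidene ketal; the oxygen of water ends in acetone and ring B gains only hydrogen. The lactone, the methyl ethers of ring A and both stereocentres are stable to aqueous acid, all by-products are volatile, and exclusion of air protects the free catechol.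

## Compound list

1 | 3-(3,4-dihydroxyphenyl)propanoic acid | OC(=O)CCc1ccc(O)c(O)c1 | starting material
2 | 3-(2,2-dimethyl-1,3-benzodioxol-5-yl)propanoic acid | OC(=O)CCc1ccc2OC(C)(C)Oc2c1 | intermediate
3 | (4S)-4-benzyl-1,3-oxazolidin-2-one | O=C1N[C@@H](Cc2ccccc2)CO1 | starting material
4 | 3-(2,2-dimethyl-1,3-benzodioxol-5-yl)propanoic pivalic anhydride | CC(C)(C)C(=O)OC(=O)CCc1ccc2OC(C)(C)Oc2c1 | intermediate
5 | (4S)-4-benzyl-3-[3-(2,2-dimethyl-1,3-benzodioxol-5-yl)propanoyl]-1,3-oxazolidin-2-one | O=C(CCc1ccc2OC(C)(C)Oc2c1)N1[C@@H](Cc2ccccc2)COC1=O | intermediate
6 | 3-(3,4-dimethoxyphenyl)propanoic acid | COc1ccc(CCC(=O)O)cc1OC | starting material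
7 | tert-butyl 3-(3,4-dimethoxyphenyl)propanoate | COc1ccc(CCC(=O)OC(C)(C)C)cc1OC | intermediate
8 | lithium (Z)-enolate of 5 | [Li]O/C(=C\Cc1ccc2OC(C)(C)Oc2c1)N1[C@@H](Cc2ccccc2)COC1=O | intermediate
9 | lithium enolate of 7 (geometry of no consequence) | [Li]OC(=CCc1ccc(OC)c(OC)c1)OC(C)(C)C | intermediate
10 | tert-butyl (3R)-4-[(4S)-4-benzyl-2-oxo-1,3-oxazolidin-3-yl]-2-[(3,4-dimethoxyphenyl)methyl]-3-[(2,2-dimethyl-1,3-benzodioxol-5-yl)methyl]-4-oxobutanoate, both C-2 epimers | COc1ccc(CC(C(=O)OC(C)(C)C)[C@H](C(=O)N2[C@@H](Cc3ccccc3)COC2=O)Cc2ccc3OC(C)(C)Oc3c2)cc1OC | intermediate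
11 | tert-butyl (3R)-2-[(3,4-dimethoxyphenyl)methyl]-4-(2,2-dimethyl-1,3-benzodioxol-5-yl)-3-(hydroxymethyl)butanoate, both C-2 epimers | COc1ccc(CC(C(=O)OC(C)(C)C)[C@H](CO)Cc2ccc3OC(C)(C)Oc3c2)cc1OC | intermediate
12 | (4R)-3-[(3,4-dimethoxyphenyl)methyl]-4-[(2,2-dimethyl-1,3-benzodioxol-5-yl)methyl]oxolan-2-one, both C3 epimers | COc1ccc(CC2C(=O)OC[C@@H]2Cc2ccc3OC(C)(C)Oc3c2)cc1OC | intermediate
13 | (3R,4R)-3-[(3,4-dimethoxyphenyl)methyl]-4-[(2,2-dimethyl-1,3-benzodioxol-5-yl)methyl]oxolan-2-one | COc1ccc(C[C@H]2C(=O)OC[C@@H]2Cc2ccc3OC(C)(C)Oc3c2)cc1OC | intermediate
14 | (3R,4R)-4-[(3,4-dihydroxyphenyl)methyl]-3-[(3,4-dimethoxyphenyl)methyl]oxolan-2-one | COc1ccc(C[C@H]2C(=O)OC[C@@H]2Cc2ccc(O)c(O)c2)cc1OC | target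

## Step count and least certain steps

Total step count: 7. Longest linear sequence: 6 (steps 1, 2, 4, 5, 6, 7); step 3 feeds the convergent branch.

**Step 4 (key step).**
- Most likely failure: statistical homocoupling of either enolate at the expense of the cross-coupling, and partial loss of facial control if the radical leaves the chelate before the bond forms. Both arise because two enolates of similar size compete for a fast and weakly discriminating oxidant.
- Fallback, from 5 and back at 13: the central bond is made in polar fashion with a two-carbon unit, and the ring A arm is attached afterwards.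
- The sodium enolate of 5 (NaN(SiMe3)2, THF, −78 °C) is alkylated with tert-butyl bromoacetate under control of the auxiliary to give the imide ester F1.
- LiBH4 gives the hydroxy ester F2, and catalytic t-BuOK closes it to the lactone F3 (the same compound as A1).
- The lithium enolate of F3 (LiN(i-Pr)2, THF, −78 °C) is alkylated with bromide A2 anti to the C4 arm to give 13.

**Step 5.**
- Most likely failure: hydride attack at the ring carbonyl of the auxiliary, because the exocyclic carbonyl is flanked by a fully branched α-carbon. Premature lactonisation of the alkoxide followed by over-reduction is also possible.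
- Fallback, from 10 and back at 11: the oxidation level is changed in two stages.
- LiOH/H2O2 (THF–H2O, 0 °C) gives the half-ester acid F4. Hydroperoxide cleaves even hindered imides at the exocyclic carbonyl.
- BH3·SMe2 (THF, 0 °C) reduces the free acid and leaves the tert-butyl ester, giving 11.

**Step 6.**
- Most likely failure: slow closure onto the hindered ester, or an equilibrium that retains part of the cis isomer. The energy difference between the two lactones is the only source of selectivity at C3.
- Fallback, from 10 and back at 13: C3 is taken from the coupling instead of from the equilibrium.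
- The epimers of 10 are separated by chromatography.
- The (2R,3R)-imide ester F5 is reduced with LiBH4 to the (2R,3R)-hydroxy ester F6.
- F6 is closed under acid catalysis (p-TsOH, toluene, 80 °C, isobutene escaping as gas), which does not touch C3, to give 13.

**Step 1.**
- Most likely failure: incomplete ketalisation and concurrent esterification of the acid by the liberated methanol. Catechol ketals form against an unfavourable equilibrium.
- Fallback, from 1 and back at 2: the acid is masked first.
- Fischer esterification (MeOH, H2SO4 cat.) gives the methyl ester F7.
- Ketalisation of this more soluble substrate under the conditions of step 1 gives the ketal ester F8.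
- LiOH (THF–H2O) gives 2.

## Further compounds

F1 | step 4 | tert-butyl (3R)-4-[(4S)-4-benzyl-2-oxo-1,3-oxazolidin-3-yl]-3-[(2,2-dimethyl-1,3-benzodioxol-5-yl)methyl]-4-oxobutanoate | CC(C)(C)OC(=O)C[C@H](C(=O)N1[C@@H](Cc2ccccc2)COC1=O)Cc1ccc2OC(C)(C)Oc2c1
F2 | step 4 | tert-butyl (3R)-4-(2,2-dimethyl-1,3-benzodioxol-5-yl)-3-(hydroxymethyl)butanoate | CC(C)(C)OC(=O)C[C@H](CO)Cc1ccc2OC(C)(C)Oc2c1
F3 | step 4 | (4R)-4-[(2,2-dimethyl-1,3-benzodioxol-5-yl)methyl]oxolan-2-one | O=C1C[C@@H](Cc2ccc3OC(C)(C)Oc3c2)CO1
F4 | step 5 | (2R)-4-tert-butoxy-3-[(3,4-dimethoxyphenyl)methyl]-2-[(2,2-dimethyl-1,3-benzodioxol-5-yl)methyl]-4-oxobutanoic acid, both C-3 epimers | COc1ccc(CC(C(=O)OC(C)(C)C)[C@H](C(=O)O)Cc2ccc3OC(C)(C)Oc3c2)cc1OC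
F5 | step 6 | tert-butyl (2R,3R)-4-[(4S)-4-benzyl-2-oxo-1,3-oxazolidin-3-yl]-2-[(3,4-dimethoxyphenyl)methyl]-3-[(2,2-dimethyl-1,3-benzodioxol-5-yl)methyl]-4-oxobutanoate | COc1ccc(C[C@@H](C(=O)OC(C)(C)C)[C@H](C(=O)N2[C@@H](Cc3ccccc3)COC2=O)Cc2ccc3OC(C)(C)Oc3c2)cc1OC
F6 | step 6 | tert-butyl (2R,3R)-2-[(3,4-dimethoxyphenyl)methyl]-4-(2,2-dimethyl-1,3-benzodioxol-5-yl)-3-(hydroxymethyl)butanoate | COc1ccc(C[C@@H](C(=O)OC(C)(C)C)[C@H](CO)Cc2ccc3OC(C)(C)Oc3c2)cc1OC
F7 | step 1 | methyl 3-(3,4-dihydroxyphenyl)propanoate | COC(=O)CCc1ccc(O)c(O)c1
F8 | step 1 | methyl 3-(2,2-dimethyl-1,3-benzodioxol-5-yl)propanoate | COC(=O)CCc1ccc2OC(C)(C)Oc2c1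
A1 | alternative 1 | (4R)-4-[(2,2-dimethyl-1,3-benzodioxol-5-yl)methyl]oxolan-2-one | O=C1C[C@@H](Cc2ccc3OC(C)(C)Oc3c2)CO1
A2 | alternative 1 | 4-(bromomethyl)-1,2-dimethoxybenzene | COc1ccc(CBr)cc1OC
A3 | alternative 2 | 3-[(3,4-dimethoxyphenyl)methyl]-4-[(2,2-dimethyl-1,3-benzodioxol-5-yl)methyl]furan-2(5H)-one | COc1ccc(CC2=C(Cc3ccc4OC(C)(C)Oc4c3)COC2=O)cc1OC
A4 | alternative 3 | (2R,3R)-1,4-bis[(4S)-4-benzyl-2-oxo-1,3-oxazolidin-3-yl]-2,3-bis[(2,2-dimethyl-1,3-benzodioxol-5-yl)methyl]butane-1,4-dione | O=C([C@H](Cc1ccc2OC(C)(C)Oc2c1)[C@@H](Cc1ccc2OC(C)(C)Oc2c1)C(=O)N1[C@@H](Cc2ccccc2)COC1=O)N1[C@@H](Cc2ccccc2)COC1=O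
A5 | alternative 3 | (3R,4R)-3,4-bis[(2,2-dimethyl-1,3-benzodioxol-5-yl)methyl]oxolan-2-one | CC1(C)Oc2ccc(C[C@H]3C(=O)OC[C@@H]3Cc3ccc4OC(C)(C)Oc4c3)cc2O1
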